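## Retrosynthetic overview
1. Remove both TBS groups, then cut the allyl–allyl bond C9–C10. This gives lithiated geranyl phenyl sulfone and a C1–C9 allylic bromide; the sulfonyl group is excised afterwards with Pd/hydride.
2. The E-C7=C8 alkene comes from cross-metathesis of a terminal alkene with methacrolein, followed by CHO → CH2OH → CH2Br.
3. The key bond C5–C6 comes from reagent-controlled asymmetric carbonyl allylation (allylboration) of the C1–C5 enal, which sets 5R.
4. The C1–C5 enal comes from the same two operations on furan-3-carbaldehyde: allylboration sets 1S and methacrolein metathesis sets 3E.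
5. No ring is formed. The furan is the only ring and is bought in.

Chain numbering: C1 is the furyl carbinol carbon and C17 is the chain end. The target is (1S,3E,5R,7E,11E)-1-(furan-3-yl)-4,8,12,16-tetramethylheptadeca-3,7,11,15-tetraene-1,5-diol.

Assumption: both enantiomers of B-methoxydiisopinocampheylborane, allylmagnesium bromide solution, methacrolein, geranyl bromide and sodium benzenesulfinate are taken as catalogue items. The sulfone-bearing carbon made in the fragment coupling is an epimer mixture that the next step erases.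

## Route

Step 1
Reactants: 1 (−)-B-methoxydiisopinocampheylborane (both Ipc groups from (+)-α-pinene); 2 allylmagnesium bromide
Product: 3 B-allyldiisopinocampheylborane, (+)-α-pinene series, kept as a salt-free pentane solution
Conditions: Et2O, 0 °C to rt, 1 h; evaporate, take up in pentane, filter off the Mg salts under Ar
Reagents that add atoms: none
Why: Transmetalation from magnesium to boron is fast and quantitative, and removing the magnesium salts gives the reagent that reacts cleanly at −100 °C; no stereocentre is made.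

Step 2
Reactants: 4 furan-3-carbaldehyde; 3 B-allyldiisopinocampheylborane, (+)-α-pinene series
Product: 6 (S)-1-(furan-3-yl)but-3-en-1-ol, via borinate ester 5 (not isolated)
Conditions: 3 (1.2 equiv), Et2O/pentane, −100 °C, 1 h; then 3 M NaOH, 30% H2O2, 0 °C to rt
Reagents that add atoms: none
Why: In this Brown asymmetric allylboration (carbonyl allylation), the closed chair transition state with (+)-α-pinene-derived ligands delivers allyl to the Si face of an aryl aldehyde, which sets C1 as S in high ee, and alkaline peroxide then frees the alcohol without harming the furan.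

Step 3
Reactants: 6 (S)-1-(furan-3-yl)but-3-en-1-ol
Product: 7 (S)-tert-butyl{[1-(furan-3-yl)but-3-en-1-yl]oxy}dimethylsilane
Conditions: TBSCl, imidazole, DMF, rt
Reagents that add atoms: tert-butyldimethylsilyl chloride, CC(C)(C)[Si](C)(C)Cl
Why: Standard silyl ether protection of a secondary alcohol takes place at oxygen only, so C1 is untouched.

Step 4
Reactants: 7 TBS ether; 8 methacrolein
Product: 9 (2E,5S)-5-[(tert-butyldimethylsilyl)oxy]-5-(furan-3-yl)-2-methylpent-2-enal
Conditions: 8 (5 equiv, freshly distilled), second-generation Hoveyda–Grubbs catalyst RuCl2(H2IMes)(=CH-C6H4-2-OiPr) (5 mol %), CH2Cl2, 40 °C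
Reagents that add atoms: none
Why: Olefin cross-metathesis of a reactive terminal alkene with methacrolein, which does not homodimerise, favours the cross product and gives the thermodynamically preferred E-trisubstituted enal, while the furan and silyl ether are inert to the ruthenium carbene.

Step 5
Reactants: 10 (+)-B-methoxydiisopinocampheylborane (both Ipc groups from (−)-α-pinene); 2 allylmagnesium bromide
Product: 11 B-allyldiisopinocampheylborane, (−)-α-pinene series, kept as a salt-free pentane solution
Conditions: Et2O, 0 °C to rt, 1 h; evaporate, take up in pentane, filter off the Mg salts under Ar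
Reagents that add atoms: none
Why: This is the same magnesium-to-boron transmetalation as in step 1, carried out in the enantiomeric ligand series.

Step 6 (key step)
Reactants: 9 C1–C5 enal; 11 B-allyldiisopinocampheylborane, (−)-α-pinene series
Product: 13 (4R,5E,8S)-8-[(tert-butyldimethylsilyl)oxy]-8-(furan-3-yl)-5-methylocta-1,5-dien-4-ol, via borinate ester 12 (not isolated)
Conditions: 11 (1.4 equiv), Et2O/pentane, −100 °C, 2 h; then 3 M NaOH, 30% H2O2, 0 °C to rt; chromatography
Reagents that add atoms: none
Why: This Brown allylboration (intermolecular carbonyl allylation) is purely reagent-controlled because the existing centre is remote, so the (−)-α-pinene-derived reagent attacks the Re face of the α-methyl enal in 1,2-fashion and sets the new carbinol (C5 of the target) as R under neutral conditions that spare the enal, silyl ether and furan.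

Step 7
Reactants: 13 homoallylic/allylic alcohol
Product: 14 3-[(1S,3E,5R)-1,5-bis[(tert-butyldimethylsilyl)oxy]-4-methylocta-3,7-dien-1-yl]furan
Conditions: TBSOTf, 2,6-lutidine, CH2Cl2, −78 to 0 °C
Reagents that add atoms: tert-butyldimethylsilyl triflate, CC(C)(C)[Si](C)(C)OS(=O)(=O)C(F)(F)F
Why: The silyl triflate with a hindered base silylates the encumbered allylic alcohol quickly at low temperature without ionising it, so both stereocentres are retained.

Step 8
Reactants: 14 bis-TBS ether; 8 methacrolein
Product: 15 (2E,5R,6E,9S)-5,9-bis[(tert-butyldimethylsilyl)oxy]-9-(furan-3-yl)-2,6-dimethylnona-2,6-dienal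
Conditions: 8 (10 equiv), RuCl2(H2IMes)(=CH-C6H4-2-OiPr) (2 × 4 mol %), CH2Cl2, 40 °C
Reagents that add atoms: none
Why: In this olefin cross-metathesis only the monosubstituted alkene engages the catalyst, because the hindered trisubstituted C3=C4 alkene is unreactive and no viable ring closure exists, and the E-enal again results.

Step 9
Reactants: 15 dienal
Product: 16 (2E,5R,6E,9S)-5,9-bis[(tert-butyldimethylsilyl)oxy]-9-(furan-3-yl)-2,6-dimethylnona-2,6-dien-1-ol
Conditions: DIBAL-H (1.5 equiv), CH2Cl2, −78 °C; aq. Rochelle salt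
Reagents that add atoms: none
Why: DIBAL-H reduces enals cleanly in 1,2-fashion at −78 °C in an aprotic medium, which avoids any base-induced loss of the δ-silyloxy group.

Step 10
Reactants: 16 allylic alcohol
Product: 17 3-[(1S,3E,5R,7E)-9-bromo-1,5-bis[(tert-butyldimethylsilyl)oxy]-4,8-dimethylnona-3,7-dien-1-yl]furan
Conditions: CBr4, PPh3, 2,6-lutidine (0.2 equiv), CH2Cl2, −20 to 0 °C; short silica plug, used at once
Reagents that add atoms: carbon tetrabromide, BrC(Br)(Br)Br
Why: The Appel reaction converts a primary allylic alcohol to the bromide by SN2 under near-neutral conditions, so the alkene geometry, silyl ethers and furan survive.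

Step 11
Reactants: 18 geranyl bromide; 19 sodium benzenesulfinate
Product: 20 geranyl phenyl sulfone, {[(2E)-3,7-dimethylocta-2,6-dien-1-yl]sulfonyl}benzene
Conditions: DMF, rt, 12 h
Reagents that add atoms: none
Why: S-alkylation of the soft sulfinate by a primary allylic bromide is an SN2 reaction that keeps the E geometry.

Step 12
Reactants: 20 geranyl phenyl sulfone; 17 allylic bromide
Product: 22 C10-phenylsulfonyl derivative of the bis-TBS-protected target (C10 epimer mixture), via lithiated sulfone 21 (not isolated)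
Conditions: n-BuLi (1.05 equiv), THF, −78 °C, 30 min; then 17, −78 to −20 °C
Reagents that add atoms: none
Why: In this sulfone-stabilised carbanion alkylation (Biellmann-type allyl–allyl coupling) the allyl sulfone anion reacts at its α-carbon and the primary allylic bromide by direct SN2, so the C9–C10 bond forms with all alkene positions and geometries fixed.

Step 13
Reactants: 22 allylic sulfone
Product: 23 3-[(1S,3E,5R,7E,11E)-1,5-bis[(tert-butyldimethylsilyl)oxy]-4,8,12,16-tetramethylheptadeca-3,7,11,15-tetraen-1-yl]furan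
Conditions: PdCl2(dppp) (10 mol %), LiBHEt3 (3 equiv), THF, 0 °C
Reagents that add atoms: none
Why: In this palladium-catalysed reductive desulfonylation, zerovalent palladium ionises only the allylic sulfone and hydride goes to the less substituted allyl terminus (C10), so the C11=C12 alkene stays in place and E because isomerisation would need a tertiary carbon–palladium bond.

Step 14
Reactants: 23 bis-TBS ether
Product: 24 target, (1S,3E,5R,7E,11E)-1-(furan-3-yl)-4,8,12,16-tetramethylheptadeca-3,7,11,15-tetraene-1,5-diol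
Conditions: TBAF (4 equiv), THF, 0 °C to rt; pH 7 buffer work-up
Reagents that add atoms: none
Why: Fluoride-driven desilylation cleaves only Si–O bonds, so the acid-sensitive furyl and allylic carbinols are released with C1 (S) and C5 (R) intact.

## Compound list
1 | (−)-B-methoxydiisopinocampheylborane, (+)-α-pinene series | COB([C@@H]1C[C@@H]2C[C@H]([C@H]1C)C2(C)C)[C@@H]1C[C@@H]2C[C@H]([C@H]1C)C2(C)C | starting material
2 | allylmagnesium bromide | C=CC[Mg]Br | starting material
3 | B-allyldiisopinocampheylborane, (+)-α-pinene series | C=CCB([C@@H]1C[C@@H]2C[C@H]([C@H]1C)C2(C)C)[C@@H]1C[C@@H]2C[C@H]([C@H]1C)C2(C)C | intermediate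
4 | furan-3-carbaldehyde | O=Cc1ccoc1 | starting material
5 | (S)-1-(furan-3-yl)but-3-enyl diisopinocampheylborinate | C=CC[C@H](OB([C@@H]1C[C@@H]2C[C@H]([C@H]1C)C2(C)C)[C@@H]1C[C@@H]2C[C@H]([C@H]1C)C2(C)C)c1ccoc1 | intermediate
6 | (S)-1-(furan-3-yl)but-3-en-1-ol | C=CC[C@H](O)c1ccoc1 | intermediate
7 | TBS ether of 6 | C=CC[C@H](O[Si](C)(C)C(C)(C)C)c1ccoc1 | intermediate
8 | methacrolein | C=C(C)C=O | starting material
9 | (2E,5S)-5-(TBS-oxy)-5-(furan-3-yl)-2-methylpent-2-enal | O=C/C(C)=C/C[C@H](O[Si](C)(C)C(C)(C)C)c1ccoc1 | intermediate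
10 | (+)-B-methoxydiisopinocampheylborane, (−)-α-pinene series | COB([C@H]1C[C@H]2C[C@@H]([C@@H]1C)C2(C)C)[C@H]1C[C@H]2C[C@@H]([C@@H]1C)C2(C)C | starting material
11 | B-allyldiisopinocampheylborane, (−)-α-pinene series | C=CCB([C@H]1C[C@H]2C[C@@H]([C@@H]1C)C2(C)C)[C@H]1C[C@H]2C[C@@H]([C@@H]1C)C2(C)C | intermediate
12 | diisopinocampheylborinate of 13 | C=CC[C@@H](OB([C@H]1C[C@H]2C[C@@H]([C@@H]1C)C2(C)C)[C@H]1C[C@H]2C[C@@H]([C@@H]1C)C2(C)C)/C(C)=C/C[C@H](O[Si](C)(C)C(C)(C)C)c1ccoc1 | intermediate
13 | (4R,5E,8S)-8-(TBS-oxy)-8-(furan-3-yl)-5-methylocta-1,5-dien-4-ol | C=CC[C@@H](O)/C(C)=C/C[C@H](O[Si](C)(C)C(C)(C)C)c1ccoc1 | intermediate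
14 | 3-[(1S,3E,5R)-1,5-bis(TBS-oxy)-4-methylocta-3,7-dienyl]furan | C=CC[C@@H](O[Si](C)(C)C(C)(C)C)/C(C)=C/C[C@H](O[Si](C)(C)C(C)(C)C)c1ccoc1 | intermediate
15 | (2E,5R,6E,9S)-5,9-bis(TBS-oxy)-9-(furan-3-yl)-2,6-dimethylnona-2,6-dienal | O=C/C(C)=C/C[C@@H](O[Si](C)(C)C(C)(C)C)/C(C)=C/C[C@H](O[Si](C)(C)C(C)(C)C)c1ccoc1 | intermediate
16 | (2E,5R,6E,9S)-5,9-bis(TBS-oxy)-9-(furan-3-yl)-2,6-dimethylnona-2,6-dien-1-ol | OC/C(C)=C/C[C@@H](O[Si](C)(C)C(C)(C)C)/C(C)=C/C[C@H](O[Si](C)(C)C(C)(C)C)c1ccoc1 | intermediate
17 | 3-[(1S,3E,5R,7E)-9-bromo-1,5-bis(TBS-oxy)-4,8-dimethylnona-3,7-dienyl]furan | BrC/C(C)=C/C[C@@H](O[Si](C)(C)C(C)(C)C)/C(C)=C/C[C@H](O[Si](C)(C)C(C)(C)C)c1ccoc1 | intermediate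
18 | geranyl bromide | CC(C)=CCC/C(C)=C/CBr | starting material
19 | sodium benzenesulfinate | [Na+].[O-]S(=O)c1ccccc1 | starting material
20 | geranyl phenyl sulfone | CC(C)=CCC/C(C)=C/CS(=O)(=O)c1ccccc1 | intermediate
21 | α-lithiated geranyl phenyl sulfone | CC(C)=CCC/C(C)=C/C([Li])S(=O)(=O)c1ccccc1 | intermediate
22 | C10-phenylsulfonyl bis-TBS ether (C10 epimers) | CC(C)=CCC/C(C)=C/C(C/C(C)=C/C[C@@H](O[Si](C)(C)C(C)(C)C)/C(C)=C/C[C@H](O[Si](C)(C)C(C)(C)C)c1ccoc1)S(=O)(=O)c1ccccc1 | intermediate
23 | bis-TBS ether of the target | CC(C)=CCC/C(C)=C/CC/C(C)=C/C[C@@H](O[Si](C)(C)C(C)(C)C)/C(C)=C/C[C@H](O[Si](C)(C)C(C)(C)C)c1ccoc1 | intermediate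
24 | (1S,3E,5R,7E,11E)-1-(furan-3-yl)-4,8,12,16-tetramethylheptadeca-3,7,11,15-tetraene-1,5-diol | CC(C)=CCC/C(C)=C/CC/C(C)=C/C[C@@H](O)/C(C)=C/C[C@H](O)c1ccoc1 | target

## Step count and risks
Total steps: 14. Two of these are allylborane preparations and one is the sulfone side branch.

Longest linear sequence: 12 steps (1, 2, 3, 4, 6, 7, 8, 9, 10, 12, 13, 14), or 11 counted from furan-3-carbaldehyde.

**Step 6.** The risk is that the C5 epimer ratio falls short and the epimers are hard to separate.
- The fallback sets out from 9 and keeps the same C5–C6 bond, but moves the stereocontrol to a reduction.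
- Allylmagnesium bromide 2 is added without stereocontrol (THF, −78 °C) to give the C4-epimeric (5E,8S)-8-(TBS-oxy)-8-(furan-3-yl)-5-methylocta-1,5-dien-4-ol F1.
- Oxidation with Dess–Martin periodinane buffered with NaHCO3 (CH2Cl2, 0 °C) gives (5E,8S)-8-(TBS-oxy)-8-(furan-3-yl)-5-methylocta-1,5-dien-4-one F2. This ketone is used at once to avoid alkene migration.
- Corey–Bakshi–Shibata reduction follows, with (S)-Me-CBS oxazaborolidine and catecholborane (toluene, −78 °C). The α-methylalkenyl arm acts as the large group, which gives the R carbinol.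
- The fallback comes back to the route at 13.

**Step 8.** The risk is stalled or low-yielding cross-metathesis on the larger diene.
- The fallback sets out from 14 and replaces metathesis by oxidative cleavage and olefination.
- Chemoselective dihydroxylation of the unhindered monosubstituted alkene uses OsO4 (1 mol %) and NMO in acetone/water at 0 °C. The trisubstituted alkene is shielded and deactivated by its allylic silyloxy carbon. The product is (4R,5E,8S)-4,8-bis(TBS-oxy)-8-(furan-3-yl)-5-methyloct-5-ene-1,2-diol F3.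
- Cleavage with NaIO4 (THF/water) gives (3R,4E,7S)-3,7-bis(TBS-oxy)-7-(furan-3-yl)-4-methylhept-4-enal F4.
- An E-selective Wittig reaction with the stabilised ylide 2-(triphenylphosphoranylidene)propanal (toluene, 80 °C) comes back to the route at 15.

**Step 13.** The risk is alkene migration or E/Z erosion during desulfonylation. This fallback also covers a poor step 12.
- The fallback sets out from 17 and avoids the sulfone altogether.
- Commercial geranyl chloride is treated at −78 °C with activated barium metal (from BaI2 and lithium biphenylide in THF) to give geranylbarium chloride F5.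
- This reagent couples with bromide 17 at −78 °C in an α,α′-selective, geometry-retaining allyl–allyl cross-coupling.
- The fallback comes back to the route at 23.

## Further compounds
F1 | step 6 | (5E,8S)-8-(TBS-oxy)-8-(furan-3-yl)-5-methylocta-1,5-dien-4-ol, both C4 epimers | C=CCC(O)/C(C)=C/C[C@H](O[Si](C)(C)C(C)(C)C)c1ccoc1
F2 | step 6 | (5E,8S)-8-(TBS-oxy)-8-(furan-3-yl)-5-methylocta-1,5-dien-4-one | C=CCC(=O)/C(C)=C/C[C@H](O[Si](C)(C)C(C)(C)C)c1ccoc1
F3 | step 8 | (4R,5E,8S)-4,8-bis(TBS-oxy)-8-(furan-3-yl)-5-methyloct-5-ene-1,2-diol, both C2 epimers | OCC(O)C[C@@H](O[Si](C)(C)C(C)(C)C)/C(C)=C/C[C@H](O[Si](C)(C)C(C)(C)C)c1ccoc1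
F4 | step 8 | (3R,4E,7S)-3,7-bis(TBS-oxy)-7-(furan-3-yl)-4-methylhept-4-enal | O=CC[C@@H](O[Si](C)(C)C(C)(C)C)/C(C)=C/C[C@H](O[Si](C)(C)C(C)(C)C)c1ccoc1
F5 | step 13 | geranylbarium chloride | CC(C)=CCC/C(C)=C/C[Ba]Cl
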